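Decide before you repeat the run that in the new flask you will watch a quotient, not the clock.

in all of them: D 7.5 mM

| run | X | J | remark | time |
|---|---|---|---|---|
| Sunday's | 0.025 M | 0.20 M | run made earlier |  |
| Thursday's | 0.038 M | 0.20 M | run made earlier |  |
| flask | 0.050 M | 0.200 M |  | 20 min |

| run | time / min | X / % | Q / % |
|---|---|---|---|
| Sunday's | 1.50 | 35.9 | 66.0 |
| Sunday's | 4.00 | 24.3 | 73.5 |
| Sunday's | 8.00 | 25.7 | 74.8 |
| Sunday's | 12.0 | 24.4 | 73.6 |
| Thursday's | 1.50 | 33.9 | 64.1 |
| Thursday's | 4.00 | 26.9 | 74.7 |
| Thursday's | 8.00 | 27.0 | 73.7 |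
| Thursday's | 12.0 | 27.2 | 75.4 |

(scatter of a reading: 1 percentage point)

- the numbers in the tables scatter with a standard deviation of 1 percentage point

1. concentration of X at 20 min, in M
2. concentration of Q at 20 min, in M

Will the flask have reached its end state by the asked time? From 4.00 min to 12.0 min no reading of either run moves by more than 1.7 points, against a scatter of 1 point, and the asked 20 min lies later than the last reading, so I take the flask, with the same charges of J and D, to stand on its plateau by then.

What holds it there? Sunday's run stops with X at 24.8% and Q at 74.0% of the X charged, while [J], which was not measured, comes to about 0.182 M as its charge less the Q formed, so neither X nor J has run out, and I try [Q]/([X][J]). Sunday's run gives 16.4 L mol⁻¹, and Thursday's, from a different charge of X, with X at 27.0% and Q at 74.6%, gives 16.1 L mol⁻¹. Their mean, 16.3 L mol⁻¹, is the plateau quotient, [Q]/([X][J]) once the readings stop moving, an equilibrium constant if the plateau is an equilibrium.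

What does it give in the flask? Taking [X] as its charge less [Q], and [J] likewise, my own reckoning gives [Q] = 0.0363 M and [X] = 0.0137 M. The forecast, which differs from my reckoning in the last figure, says 0.0136 M of X (from 0.012 M to 0.0152 M) and 0.0364 M of Q (from 0.0345 M to 0.0382 M), in its words: “It looks like an equilibrium”.

The flask gives 0.0138 M of X and 0.0362 M of Q at 20 min, both inside the forecast's ranges.

    X + J + D ⇌ Q + D, rate k1*[X]*[J]*[D] forward; the back reaction follows from the equilibrium constant (K = 16.0 L mol⁻¹, k = 13.0 L² mol⁻² s⁻¹)
    D ⇌ L (K = 0.390, k = 0.00270 s⁻¹)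

At 20.0 min the X + J and Q step, both ways together, relaxes with a half-life of 0.686 min, far shorter than the 20 min of the flask. The flask's [Q] still stands at 0.0362 M at 200 min, and its values give a quotient of 16.0 L mol⁻¹. For a neighbour of this flask charged with 0.050 M of J, the plateau quotient reckons 0.0173 M of Q, and that neighbour holds 0.0172 M of Q at 20 min.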